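Late in the alpha run, at 40.0 h, 73.9% of the substrate was left and 25.9% was product. These sum to 99.8%, so I counted product as substrate lost.

common to all: substrate 0.13 M; catalyst 13 mM
- epsilon: coupling partner 0.137 M (fed, over 40 h); the very flask that is asked about, followed so far
- alpha: coupling partner 0.21 M (fed, over 40 h); run made earlier
- flask: coupling partner 0.137 M (fed, over 40 h); time 40 h

| run | time / h | product / % | substrate / % |
|---|---|---|---|
| epsilon | 1.33 | 0.8 | 99.6 |
| epsilon | 4.00 | 1.0 | 99.2 |
| epsilon | 8.00 | 3.1 | 96.6 |
| epsilon | 10.0 | 4.4 | 95.1 |
| epsilon | 15.0 | 7.5 | 92.4 |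
| epsilon | 20.0 | 10.3 | 89.8 |
| alpha | 3.00 | 0.5 | 98.8 |
| alpha | 5.00 | 2.5 | 98.0 |
| alpha | 8.00 | 5.3 | 95.1 |
| alpha | 15.0 | 11.3 | 88.8 |
| alpha | 25.0 | 18.3 | 81.2 |
| alpha | 40.0 | 25.9 | 73.9 |

(standard deviation of a reading: 0.3 percentage points)

1. concentration of product at 40 h, in M
2. concentration of substrate at 40 h, in M
3. concentration of coupling partner at 40 h, in M

The bench rule scales the percent made with the partner charge, here by 0.652, so the alpha run gave 16.9% made for this flask at 40 h. That rule treats the percent made as equal to the logarithm of one over the fraction left. In the alpha run their ratio was 1.05 at 15.0 h but 1.17 at 40.0 h, so by then the rule had passed its border.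

I therefore worked with the fraction left. At 15.0 h, the logarithms of the epsilon and alpha runs stood in the ratio 0.665, a reading close to the charge ratio. I defined the exposure per charge as that logarithm divided by the whole partner charge, and the alpha run gave 1.44 M⁻¹. For this flask I reckoned 82.1% of the substrate left, so c(substrate) 0.107 M and c(product) 0.0233 M. No run reads the partner, so I committed to no value for c(coupling partner). The forecast gave 0.024 M, 0.106 M and 0.01 M for product, substrate and partner, reasoning that “partner is not accumulating”.

The flask gave c(product) 0.0235 M, c(substrate) 0.107 M and c(coupling partner) 0.0198 M.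

    substrate + coupling partner + catalyst ⇌ product + catalyst, rate k1*[substrate]*[coupling partner]*[catalyst] forward; the back reaction follows from the equilibrium constant (K = 16.0 M⁻¹, k = 44.0 M⁻² h⁻¹)
    coupling partner → decomposed reagent (k = 0.150 h⁻¹)

During the 40 h of dosing in this flask, partner passed into decomposed reagent, 0.0380 M by 20.0 h and 0.0938 M by 40.0 h, while c(coupling partner) stood at 0.0187 M at 30.0 h. Alongside, substrate and partner passed into product, a net 18.1% of the substrate charged, with catalyst at 100% and 14% of the partner charge remaining. The exposure per charge of this flask came to 1.45 M⁻¹. For the same flask with 0.55 M of partner, 1.44 M⁻¹ gives 45.3% of the substrate left, and that flask held 47.6%.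

(The runs stem from a simulated flask from invented constants, noise included.)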